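The butenolide ring (O–C12(=O)–C11=C7–C6, germacrane numbering) is read as a (2+2+1) adduct: its tetrasubstituted C7=C11 alkene is an internal alkyne, C6–O an aldehyde and C12 carbon monoxide. One nickel-mediated operation joins a nerol-derived epoxy aldehyde (C1–C6) and a chiral propargylic silyl ether (C7–C11, C13, C14), fragments of similar size, at the hindered C6–C7 bond. The same operation forms C11–C12, closes the lactone, fixes the alkene geometry by syn addition and sets C6 under control of the C4–C5 oxirane. The ten-membered ring is closed later at C1–C10 by a Nozaki–Hiyama–Kishi reaction, and a final oxidation unveils the enone.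

Key step: step 7

Remark on the chemistry: the SMILES reads as 4S,5R,6R,8R with C3 and C6 cis on the oxirane. The oxirane therefore maps onto a Z-trisubstituted alkene, which makes nerol the source of C1–C6 and C15. Numbering used throughout: C1 ketone, C4 methyl-bearing oxirane carbon, C5 oxirane CH, C6 lactone CH–O, C7/C11 butenolide β/α carbons, C8 methacrylate carbinol, C10 bearing exocyclic C14H2, C12 lactone C=O, C13 CH2OAc.

Step 1
Reactants: 1 nerol
Product: 2 (2R,3S)-2,3-epoxynerol
Conditions: Ti(OiPr)4 (cat.), D-(−)-diethyl tartrate (cat.), tBuOOH, 4 Å MS, CH2Cl2, −20 °C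
Reagents that add atoms: tert-butyl hydroperoxide, CC(C)(C)OO
Why: Sharpless asymmetric epoxidation is directed by the allylic hydroxyl, so only the C4=C5 alkene reacts; D-(−)-tartrate should give the (2R,3S) epoxide (C4 S, C5 R), and the Z geometry of nerol is carried stereospecifically into the cis relation of C3 and C6.

Step 2
Reactants: 2 (2R,3S)-2,3-epoxynerol
Product: 3 (2S,3S)-3-methyl-3-(4-methylpent-3-en-1-yl)oxirane-2-carbaldehyde
Conditions: TEMPO (cat.), PhI(OAc)2, CH2Cl2, rt
Reagents that add atoms: none
Why: Oxoammonium-mediated (TEMPO) oxidation stops at the aldehyde under nearly neutral conditions that should leave the oxirane, its configuration and the trisubstituted alkene untouched.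

Step 3
Reactants: 4 tert-butyldimethyl(prop-2-yn-1-yloxy)silane
Product: 6 4-[(tert-butyldimethylsilyl)oxy]but-2-ynal, via lithium acetylide 5 (not isolated)
Conditions: nBuLi, THF, −78 °C; DMF; aq. NH4Cl
Reagents that add atoms: N,N-dimethylformamide, CN(C)C=O
Why: Formylation of a lithium acetylide with DMF is the standard route to alkynals, and the silyl ether is inert to nBuLi at low temperature.

Step 4
Reactants: 7 (1-bromovinyl)trimethylsilane; 8 2-(chloromethyl)-4,4,5,5-tetramethyl-1,3,2-dioxaborolane
Product: 11 4,4,5,5-tetramethyl-2-[2-(trimethylsilyl)allyl]-1,3,2-dioxaborolane, via Grignard reagent 9 (not isolated), via boronate complex 10 (not isolated)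
Conditions: Mg, THF; then 8, −78 °C to rt
Reagents that add atoms: none
Why: Matteson homologation: the alkenyl Grignard reagent adds to boron and the ate complex rearranges by 1,2-migration with loss of chloride, which places a CH2 group between boron and the silylated alkene carbon.

Step 5
Reactants: 6 4-[(tert-butyldimethylsilyl)oxy]but-2-ynal; 11 2-(trimethylsilyl)allyl pinacol boronate
Product: 13 (4R)-1-[(tert-butyldimethylsilyl)oxy]-6-(trimethylsilyl)hept-6-en-2-yn-4-ol, via borate ester 12 (not isolated)
Conditions: (R)-TRIP phosphoric acid (5 mol%), toluene, −30 °C; aqueous work-up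
Reagents that add atoms: none
Why: Chiral phosphoric acid-catalysed allylboration runs through a closed chair transition state; the (R)-acid should direct attack to the Re face of the non-enolisable alkynal as it does for aryl and alkenyl aldehydes, which sets C8 as R, and allyl transposition regenerates the 2-silylallyl unit.

Step 6
Reactants: 13 (4R)-propargylic alcohol
Product: 14 (4R)-1,4-bis[(tert-butyldimethylsilyl)oxy]-6-(trimethylsilyl)hept-6-en-2-yne
Conditions: TBSCl, imidazole, DMF, rt
Reagents that add atoms: tert-butyldimethylsilyl chloride, CC(C)(C)[Si](C)(C)Cl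
Why: Standard silylation removes the only acidic proton, which would otherwise protonate the nickel–carbon bond in step 7, and enlarges the C7 substituent relative to the C11 substituent.

Step 7
Reactants: 3 epoxy aldehyde; 14 bis-silyl ether alkyne
Product: 17 (5R)-3-{[(tert-butyldimethylsilyl)oxy]methyl}-4-[(1R)-1-[(tert-butyldimethylsilyl)oxy]-3-(trimethylsilyl)but-3-en-1-yl]-5-[(2R,3S)-3-methyl-3-(4-methylpent-3-en-1-yl)oxiran-2-yl]furan-2(5H)-one, via oxanickelacycle 15 (not isolated), via acylnickelacycle 16 (not isolated)
Conditions: Ni(cod)2 (1.1 equiv), SIPr (1.1 equiv), toluene, rt, 14 then slow addition of 3; then CO (1 atm), rt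
Reagents that add atoms: carbon monoxide, [C-]#[O+]
Why: Proposed new method: SIPr-ligated zerovalent nickel binds alkyne 14 and the aldehyde of 3 and couples them oxidatively to the five-membered oxanickelacyclopentene 15 (C6–C7 bond, syn across the alkyne); CO then inserts into the Ni–C11 bond to give the six-membered acylnickelacycle 16 (C11–C12 bond), and C(acyl)–O reductive elimination releases the five-membered lactone, so the butenolide is closed as a formal (2+2+1) annulation. The closest known reaction types are the nickel/carbene-catalysed reductive coupling of alkynes with aldehydes (same metallacycle), the intramolecular hetero-Pauson–Khand reaction of alkynals with Mo(CO)6 or Ru3(CO)12, and the nickel-catalysed (2+2+1) carbonylation of alkynes with imines; a preparative intermolecular union of two functionalised partners goes beyond them. C6 is the only new stereocentre and is controlled by the oxirane: in the Felkin–Anh (and equally the Cornforth) arrangement the C5–O bond lies anti to the incoming alkyne carbon and the C3 chain, cis to the formyl group, blocks the other face, which should give 6R (C5–O and C6–O anti), the sense known for α-oxygenated aldehydes in nickel couplings. The regiochemistry needed (C–C bond at the more hindered alkyne carbon C7, nickel at C11) is the one bulky carbene ligands enforce, because the small CH2OTBS group is placed next to the ligand. Chemoselectivity rests on the absence of carbon–halogen bonds, esters and enones: silyl ethers, the vinylsilane and the trisubstituted alkene are poor partners for zerovalent nickel, and CO is admitted only after the metallacycle has formed. The cis relation of C6 and C12 on C7=C11 that lactone closure requires follows from the syn addition.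

Step 8
Reactants: 17 bis-silyl ether butenolide
Product: 18 C8,C13-diol (5R)-4-[(1R)-1-hydroxy-3-(trimethylsilyl)but-3-en-1-yl]-3-(hydroxymethyl)-5-[(2R,3S)-3-methyl-3-(4-methylpent-3-en-1-yl)oxiran-2-yl]furan-2(5H)-one
Conditions: HF·pyridine, pyridine, THF, 0 °C to rt
Reagents that add atoms: none
Why: Buffered fluoride desilylation cleaves both O–Si bonds without base, which would enolise the butenolide next to the oxirane, while trisubstituted oxiranes and the C–Si bond of the vinylsilane normally survive these conditions.

Step 9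
Reactants: 18 C8,C13-diol
Product: 19 C13 monoacetate (C8–OH free)
Conditions: AcCl (1.05 equiv), 2,4,6-collidine, CH2Cl2, −78 °C
Reagents that add atoms: acetyl chloride, CC(=O)Cl
Why: Kinetically selective acylation: with a hindered pyridine base at low temperature the primary allylic C13–OH should react well before the hindered secondary C8–OH.

Step 10
Reactants: 19 C13 monoacetate
Product: 20 C8 methacrylate, C13 acetate
Conditions: methacrylic anhydride, Et3N, DMAP (cat.), CH2Cl2, 0 °C to rt
Reagents that add atoms: methacrylic anhydride, C=C(C)C(=O)OC(=O)C(C)=C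
Why: DMAP-catalysed esterification acylates the remaining secondary alcohol with retention at C8, since the C–O bond is not touched, under bases too weak to deprotonate C6.

Step 11
Reactants: 20 diester
Product: 22 C1 aldehyde (3-oxopropyl group on the oxirane), via ozonide 21 (not isolated)
Conditions: O3 (to the Sudan Red 7B end point), CH2Cl2, −78 °C; Me2S
Reagents that add atoms: ozone, [O-][O+]=O
Why: Ozonolysis (Criegee mechanism) should pick the only electron-rich trisubstituted alkene, because the methacrylate and butenolide alkenes are electron-poor and the α-silyl 1,1-disubstituted alkene is hindered and electronically closer to a monosubstituted alkene.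

Step 12
Reactants: 22 C1 aldehyde with vinylsilane
Product: 23 C1 aldehyde with 2-iodoalkene at C10
Conditions: NIS, MeCN, rt, dark
Reagents that add atoms: N-iodosuccinimide, O=C1CCC(=O)N1I
Why: Iododesilylation of a 2-silyl-1-alkene with NIS in acetonitrile is an established neutral route to 2-iodo-1-alkenes, and no other electron-rich alkene is left to compete for the iodonium source.

Step 13
Reactants: 23 iodo aldehyde
Product: 25 ten-membered allylic alcohol (C1–OH as either epimer), via alkenylchromium species 24 (not isolated)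
Conditions: CrCl2 (excess), NiCl2 (cat.), DMSO/THF, rt, slow addition at high dilution
Reagents that add atoms: none
Why: Nozaki–Hiyama–Kishi reaction: nickel-catalysed insertion into the C–I bond, transmetallation to chromium and aldehyde-selective addition tolerate lactone, esters and oxirane; 2-iodoalkenes are proven partners for medium-ring closure to exo-methylene carbinols, and the new C1 centre needs no control because it is oxidised next.

Step 14
Reactants: 25 macrocyclic allylic alcohol
Product: 26 target CNP0266914.1
Conditions: Dess–Martin periodinane, pyridine, CH2Cl2, 0 °C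
Reagents that add atoms: none
Why: Dess–Martin oxidation converts both C1 epimers into the α-methylene ketone under buffered, non-basic conditions, so the sensitive enone appears only in the last step and C4, C5, C6 and C8 are not disturbed.

Compound list
1 | nerol, (2Z)-3,7-dimethylocta-2,6-dien-1-ol | CC(C)=CCC/C(C)=C\CO | starting material
2 | (2R,3S)-2,3-epoxynerol | CC(C)=CCC[C@]1(C)O[C@@H]1CO | intermediate
3 | (2S,3S)-3-methyl-3-(4-methylpent-3-en-1-yl)oxirane-2-carbaldehyde | CC(C)=CCC[C@]1(C)O[C@@H]1C=O | intermediate
4 | tert-butyldimethyl(prop-2-yn-1-yloxy)silane | C#CCO[Si](C)(C)C(C)(C)C | starting material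
5 | lithium acetylide of 4 | [Li]C#CCO[Si](C)(C)C(C)(C)C | intermediate
6 | 4-[(tert-butyldimethylsilyl)oxy]but-2-ynal | O=CC#CCO[Si](C)(C)C(C)(C)C | intermediate
7 | (1-bromovinyl)trimethylsilane | C=C(Br)[Si](C)(C)C | starting material
8 | 2-(chloromethyl)-4,4,5,5-tetramethyl-1,3,2-dioxaborolane | ClCB1OC(C)(C)C(C)(C)O1 | starting material
9 | [1-(trimethylsilyl)vinyl]magnesium bromide | C=C([Mg]Br)[Si](C)(C)C | intermediate
10 | chloromethyl[1-(trimethylsilyl)vinyl]boronate complex, MgBr salt | C=C([Si](C)(C)C)[B-]1(CCl)OC(C)(C)C(C)(C)O1.[Mg+]Br | intermediate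
11 | 4,4,5,5-tetramethyl-2-[2-(trimethylsilyl)allyl]-1,3,2-dioxaborolane | C=C(CB1OC(C)(C)C(C)(C)O1)[Si](C)(C)C | intermediate
12 | pinacol borate ester of 13 | CC1(C)OB(O[C@@H](C#CCO[Si](C)(C)C(C)(C)C)CC(=C)[Si](C)(C)C)OC1(C)C | intermediate
13 | (4R)-1-[(tert-butyldimethylsilyl)oxy]-6-(trimethylsilyl)hept-6-en-2-yn-4-ol | O[C@@H](C#CCO[Si](C)(C)C(C)(C)C)CC(=C)[Si](C)(C)C | intermediate
14 | (4R)-1,4-bis[(tert-butyldimethylsilyl)oxy]-6-(trimethylsilyl)hept-6-en-2-yne | CC(C)(C)[Si](C)(C)O[C@@H](C#CCO[Si](C)(C)C(C)(C)C)CC(=C)[Si](C)(C)C | intermediate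
15 | SIPr-ligated oxanickelacyclopentene (ring Ni–O–C6–C7=C11) | CC(C)=CCC[C@]1(C)O[C@@H]1[C@@H]1O[Ni](=C2N(c3c(C(C)C)cccc3C(C)C)CCN2c2c(C(C)C)cccc2C(C)C)C(CO[Si](C)(C)C(C)(C)C)=C1[C@H](O[Si](C)(C)C(C)(C)C)CC(=C)[Si](C)(C)C | intermediate
16 | SIPr-ligated acylnickelacycle (ring Ni–O–C6–C7=C11–C12(=O)) | CC(C)=CCC[C@]1(C)O[C@@H]1[C@@H]1O[Ni](=C2N(c3c(C(C)C)cccc3C(C)C)CCN2c2c(C(C)C)cccc2C(C)C)C(=O)C(CO[Si](C)(C)C(C)(C)C)=C1[C@H](O[Si](C)(C)C(C)(C)C)CC(=C)[Si](C)(C)C | intermediate
17 | bis-silyl ether butenolide (4S,5R,6R,8R) | CC(C)=CCC[C@]1(C)O[C@@H]1[C@@H]1OC(=O)C(CO[Si](C)(C)C(C)(C)C)=C1[C@H](O[Si](C)(C)C(C)(C)C)CC(=C)[Si](C)(C)C | intermediate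
18 | C8,C13-diol butenolide | CC(C)=CCC[C@]1(C)O[C@@H]1[C@@H]1OC(=O)C(CO)=C1[C@H](O)CC(=C)[Si](C)(C)C | intermediate
19 | C13 acetate, C8 alcohol | CC(C)=CCC[C@]1(C)O[C@@H]1[C@@H]1OC(=O)C(COC(C)=O)=C1[C@H](O)CC(=C)[Si](C)(C)C | intermediate
20 | C13 acetate, C8 methacrylate | CC(C)=CCC[C@]1(C)O[C@@H]1[C@@H]1OC(=O)C(COC(C)=O)=C1[C@H](OC(=O)C(C)=C)CC(=C)[Si](C)(C)C | intermediate
21 | 1,2,4-trioxolane (ozonide) of the C1 isopropylidene alkene of 20 | CC1(C)OOC(CC[C@]2(C)O[C@@H]2[C@@H]2OC(=O)C(COC(C)=O)=C2[C@H](OC(=O)C(C)=C)CC(=C)[Si](C)(C)C)O1 | intermediate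
22 | C1 aldehyde with C10 vinylsilane | O=CCC[C@]1(C)O[C@@H]1[C@@H]1OC(=O)C(COC(C)=O)=C1[C@H](OC(=O)C(C)=C)CC(=C)[Si](C)(C)C | intermediate
23 | C1 aldehyde with C10 vinyl iodide | O=CCC[C@]1(C)O[C@@H]1[C@@H]1OC(=O)C(COC(C)=O)=C1[C@H](OC(=O)C(C)=C)CC(=C)I | intermediate
24 | alkenylchromium dichloride derived from 23 | O=CCC[C@]1(C)O[C@@H]1[C@@H]1OC(=O)C(COC(C)=O)=C1[C@H](OC(=O)C(C)=C)CC(=C)[Cr](Cl)Cl | intermediate
25 | ten-membered C1 allylic alcohol (C1 unassigned, both epimers used) | C=C(C)C(=O)O[C@@H]1CC(=C)C(O)CC[C@]2(C)O[C@@H]2[C@@H]2OC(=O)C(COC(C)=O)=C21 | intermediate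
26 | CNP0266914.1 (4S,5R,6R,8R) | C=C(C)C(=O)O[C@@H]1CC(=C)C(=O)CC[C@]2(C)O[C@@H]2[C@@H]2OC(=O)C(COC(C)=O)=C21 | target

Total step count: 14. Longest linear sequence: 11 steps (4 → 6 → 13 → 14 → 17 → 18 → 19 → 20 → 22 → 23 → 25 → 26).

Steps most likely to fail

**Step 7.** The oxidative cyclisation may form the C–C bond at the less hindered alkyne carbon. Zerovalent nickel may instead dimerise the aldehyde in a Tishchenko manner or open the oxirane, and CO may strip nickel from the metallacycle before it inserts.

The fallback uses known chemistry, sets out from 14 and 3 and comes back at 17. It builds C11–C12 first, at the carbon where steric control helps.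
- Alkyne 14 would be turned with Ti(OiPr)4 and c-C5H9MgCl into its titanacyclopropene.
- CO2 would insert at the less hindered C11, and iodine would cleave the remaining C7–Ti bond with retention to give (2Z,4R)-3-iodo-2-(silyloxymethyl)dienoic acid F1.
- TMSCHN2 would give its methyl ester F2.
- Nozaki–Hiyama–Kishi addition of F2 to 3 (CrCl2, NiCl2 cat., DMF), again under Felkin control, would be followed by spontaneous lactonisation of the cis-disposed alkoxide and ester to give 17.

**Step 13.** Intermolecular addition (oligomerisation) may outrun closure of the ten-membered ring. Low-valent nickel and chromium may also ionise the activated allylic acetate or reduce the conjugated esters.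

The fallback sets out from 17 and comes back at 26. The ring would be closed before the esters are installed, so that the organochromium step meets only silyl ethers.
- Ozonolysis of 17 would give bis-silyl ether aldehyde F3.
- NIS would give bis-silyl ether iodo aldehyde F4.
- Nozaki–Hiyama–Kishi closure would give macrocyclic bis-silyl ether alcohol F5.
- Dess–Martin oxidation would give macrocyclic bis-silyl ether enone F6.
- HF·pyridine would give enone diol F7.
- AcCl/collidine would give enone C13 monoacetate F8.
- Methacrylic anhydride with DMAP would then deliver 26.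

**Step 11.** Ozone may also attack the vinylsilane, which would mean loss of the handle for ring closure, before the trisubstituted alkene is consumed.

The fallback sets out from 20 and comes back at 22. Cleavage would be split into a dihydroxylation and a glycol cleavage. OsO4 (cat.) with NMO in acetone–water at 0 °C would give C1,isopropyl diol F9, whose carbinol configuration is inconsequential. NaIO4 on silica in CH2Cl2 would then give 22.

Further compounds
F1 | step 7 | (2Z,4R)-4-[(tert-butyldimethylsilyl)oxy]-2-{[(tert-butyldimethylsilyl)oxy]methyl}-3-iodo-6-(trimethylsilyl)hepta-2,6-dienoic acid | OC(=O)/C(CO[Si](C)(C)C(C)(C)C)=C(\I)[C@H](O[Si](C)(C)C(C)(C)C)CC(=C)[Si](C)(C)C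
F2 | step 7 | methyl ester of F1 | COC(=O)/C(CO[Si](C)(C)C(C)(C)C)=C(\I)[C@H](O[Si](C)(C)C(C)(C)C)CC(=C)[Si](C)(C)C
F3 | step 13 | bis-silyl ether C1 aldehyde with vinylsilane | O=CCC[C@]1(C)O[C@@H]1[C@@H]1OC(=O)C(CO[Si](C)(C)C(C)(C)C)=C1[C@H](O[Si](C)(C)C(C)(C)C)CC(=C)[Si](C)(C)C
F4 | step 13 | bis-silyl ether C1 aldehyde with vinyl iodide | O=CCC[C@]1(C)O[C@@H]1[C@@H]1OC(=O)C(CO[Si](C)(C)C(C)(C)C)=C1[C@H](O[Si](C)(C)C(C)(C)C)CC(=C)I
F5 | step 13 | macrocyclic bis-silyl ether C1 alcohol (C1 unassigned) | CC(C)(C)[Si](C)(C)O[C@@H]1CC(=C)C(O)CC[C@]2(C)O[C@@H]2[C@@H]2OC(=O)C(CO[Si](C)(C)C(C)(C)C)=C21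
F6 | step 13 | macrocyclic bis-silyl ether enone | CC(C)(C)[Si](C)(C)O[C@@H]1CC(=C)C(=O)CC[C@]2(C)O[C@@H]2[C@@H]2OC(=O)C(CO[Si](C)(C)C(C)(C)C)=C21
F7 | step 13 | macrocyclic enone C8,C13-diol | O[C@@H]1CC(=C)C(=O)CC[C@]2(C)O[C@@H]2[C@@H]2OC(=O)C(CO)=C21
F8 | step 13 | macrocyclic enone C13 acetate, C8 alcohol | O[C@@H]1CC(=C)C(=O)CC[C@]2(C)O[C@@H]2[C@@H]2OC(=O)C(COC(C)=O)=C21
F9 | step 11 | vicinal diol from the isopropylidene alkene of 20 (carbinol centre unassigned) | CC(C)(O)C(O)CC[C@]1(C)O[C@@H]1[C@@H]1OC(=O)C(COC(C)=O)=C1[C@H](OC(=O)C(C)=C)CC(=C)[Si](C)(C)C
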